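Remark on the chemistry (assumption): ring B is the cinnamoyl ring, numbered from the carbon that carries the enone bridge (C1 bridge, C2 OMe, C3 prenyl, C4 OH). Ring A is the 3,4-dihydroxybenzoyl ring. The ring B numbers are kept for all intermediates.

## Analysis of the target

Licoagrochalcone C (19) is an (E)-chalcone, two benzene rings joined by a C(=O)-CH=CH bridge. It has no stereocentre; the only stereochemical element is the E double bond, which is the thermodynamic outcome of an aldol condensation. Ring A is a plain catechol ketone and can be bought as the acetophenone. Ring B is the difficulty: it is 1,2,3,4-tetrasubstituted, with the bridge on C1, methoxy on C2, prenyl on C3 and a free hydroxyl on C4. Of the two ring B oxygens only O2 is methylated, yet in a 2,4-dioxygenated benzaldehyde O2 is the chelated, less reactive one, and the prenyl group must enter at the crowded position between the two oxygens. The sensitive groups are the prenyl alkene next to a free phenol (acid closes it to a 2,2-dimethylchroman), the catechol (oxidised in base and air) and the enone. The strategy rests on the adjacency of C2-OMe and C3-CH2 beside the C4 oxygen: this is the substitution pattern of a C2-C3 aryne that has taken an oxygen nucleophile at C2 and an allyl group at C3, and a methyl tert-allyl ether can supply both from one molecule.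

## Retrosynthetic reasoning

19 to 18. The three phenolic O-H bonds are traced back to methoxymethyl ethers. This acetal survives alkyllithium, fluoride and hydroxide and leaves under acid mild enough for the prenyl group. On C4 it also serves earlier as a directing group for lithiation and as the inductive substituent that polarises the aryne.

18 to 14 and 16. The enone Cα=Cβ bond is cut, which is an aldol condensation between aldehyde 14 and methyl ketone 16. This separates the trivial ring A (16 is the doubly protected form of commercial 15) from ring B. The forward reaction only has to give the E alkene, which equilibration under base secures.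

14 to 13. The formyl group is masked as the dioxolane 13. The mask is needed because the earlier steps use an alkyllithium, and because a free formyl group on C1 would polarise the aryne against the desired mode of addition.

13 to 8 and 10 (key disconnection). The C2-O bond to the methoxy oxygen and the C3-CH2 bond of the prenyl group are cut together. They sit on neighbouring carbons and both fragments, O-methyl and allyl, belong to the single ether 10. Cutting them separately would mean a C-prenylation between two oxygens followed by selective methylation of the hindered O2. The combined cut forms two bonds in one step and differentiates O2 from O4 automatically, since O2 comes from the ether and O4 is in the ring from the start. The forward reaction must add oxygen at C2 of the aryne from 8 and pass the allyl group, with transposition, to C3.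

8 to 7 to 6. The triflate S-O bond goes back to phenol 7, and the phenol to the diethylcarbamate 6. The carbamate is chosen because it is the strongest oxygen-based director for lithiation and has no N-H that could add to a neighbouring aldehyde.

6 to 4. The C3-Si bond is cut. C3 is the one ring position flanked by both oxygen substituents, so deprotonation of 4 is directed there by the carbamate and the acetal ether together.

4 to 3 to 2 to 1. The acetal, the carbamate and the C4 ether are removed in turn. The order follows the hydrogen bond in 1: O4 is free and reacts first, O2 is acylated second, and the aldehyde is masked once no free phenol remains beside it.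

10 to 9. The O-CH3 bond is cut, a methylation of the tertiary allylic alcohol 9.

## Alternatives that were turned down

Alternative 1: Ring B is disconnected at its C1-C6 bond to an open-chain diketo ester with a masked terminal aldehyde, methyl 7,7-dimethoxy-4-(3-methylbut-2-en-1-yl)-3,5-dioxoheptanoate (A1).
- Forward key step: NaOMe is meant to join chain C2 of A1 to chain C7 and aromatise to methyl 2,4-dihydroxy-3-(3-methylbut-2-en-1-yl)benzoate (A2).
- For: in A1 the prenyl group is put on the central carbon of a 1,3-diketone by simple C-alkylation and must end up between the two ring oxygens of A2. On this point it is stronger than the chosen route, because no regiochemistry on an aromatic ring is involved.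
- Against: a dimethyl acetal is not an electrophile under methoxide, so the closure needs a separate unmasking, and the free aldehyde of a tricarbonyl chain has several competing condensation modes (pyrone formation, closure from the other methylene).
- Against: A2 carries two free hydroxyls and the wrong one is the reactive one. O2 is chelated to the ester, so O4 must be protected, O2 methylated and O4 freed. The ester must then be brought to the aldehyde level by reduction and oxidation, and A1 itself takes several steps.
- Comparison: the chosen strategy starts at the aldehyde oxidation level and fixes OMe on C2 in the bond-forming event, so these corrections do not arise. What it gives up is the reliability of the carbonyl condensations.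

Alternative 2: Ring A is disconnected at two C-C bonds, which leads back to the diene 2,3-bis(trimethylsilyloxy)buta-1,3-diene (A3) and to the terminal alkyne of (E)-1-[4-(tert-butyldimethylsilyloxy)-2-methoxy-3-(3-methylbut-2-en-1-yl)phenyl]pent-1-en-4-yn-3-one (A4).
- Forward key step: a Diels-Alder addition of the diene A3 to the ynone end of A4 gives the cyclohexa-1,4-diene bis(silyl enol ether) (E)-1-[4,5-bis(trimethylsilyloxy)cyclohexa-1,4-dien-1-yl]-3-[4-(tert-butyldimethylsilyloxy)-2-methoxy-3-(3-methylbut-2-en-1-yl)phenyl]prop-2-en-1-one (A5).
- For: A3 is a simple, electron-rich diene and ynones are good dienophiles for it. The reaction type is well established, and both catechol oxygens arrive masked because A3 carries them as silyl enol ethers. On precedent for the key step it is stronger than the chosen route.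
- Against: the complexity-building step is spent on the ring that needs none, since ring A is available intact as 15. Ring B of A4, with its OMe, prenyl and O pattern, still has to be made by some other method.
- Against: A4 is a cross-conjugated enynone with a second dienophilic site, so A3 can add at the wrong end. After desilylation A5 is an acyloin that needs a two-electron oxidation to become the catechol, in the presence of a prenyl group and an electron-rich ring.
- Comparison: the chosen strategy spends its key step on ring B, where the difficulty lies, and takes ring A from 15 in one protection step.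

Alternative 3: Ring B is disconnected at C1-C2, C3-C4 and C4-C5 to 2-{[tri(propan-2-yl)silyl]oxymethyl}cyclobut-2-en-1-one (A6) and 1-methoxy-5-methylhex-4-en-1-yne (A7).
- Forward key step: heating A6 with A7 (Danheiser benzannulation: ring opening to a vinylketene, [2+2] addition, ring opening, six-electron closure) gives 3-methoxy-2-(3-methylbut-2-en-1-yl)-4-{[tri(propan-2-yl)silyl]oxymethyl}phenol (A8).
- For: all four substituents of A8 are placed regiospecifically in one thermal step of a known reaction class, and C4-OH is born free next to C2-OMe. On precedent and on regiocontrol it is stronger than the chosen route.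
- Against: both partners are bespoke. A6 is a cyclobutenone unsubstituted at C3 and C4, which is volatile and prone to polymerise. A7 is an ynol ether with a skipped ene-yne that can isomerise. Each needs its own multistep synthesis.
- Against: after the key step A8 still needs protection of the phenol, desilylation and oxidation to reach an aldehyde of the type of 14.
- Comparison: the chosen strategy uses a commercial benzaldehyde as the ring and one simple ether as the source of both substituents, at the price of a key step without direct precedent.

Key step: step 8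

## Route

Step 1
Reactants: 1 2,4-dihydroxybenzaldehyde
Product: 2 2-hydroxy-4-(methoxymethoxy)benzaldehyde
Conditions: MOMCl (1 equiv), K2CO3, acetone, 0 °C to rt
Reagents that add atoms: chloromethyl methyl ether, COCCl
Why: Williamson-type O-alkylation; the C2 hydroxyl is held in a hydrogen bond to the formyl group and is less acidic than the C4 hydroxyl para to it, so one equivalent of the chloride should alkylate O4 only.

Step 2
Reactants: 2 2-hydroxy-4-(methoxymethoxy)benzaldehyde
Product: 3 2-formyl-5-(methoxymethoxy)phenyl diethylcarbamate
Conditions: ClC(O)NEt2, K2CO3, MeCN, reflux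
Reagents that add atoms: N,N-diethylcarbamoyl chloride, CCN(CC)C(=O)Cl
Why: O-carbamoylation of the phenoxide; a tertiary carbamate has no N-H that could close onto the neighbouring aldehyde and is the strongest oxygen-based director for the later lithiation.

Step 3
Reactants: 3 2-formyl-5-(methoxymethoxy)phenyl diethylcarbamate
Product: 4 2-(1,3-dioxolan-2-yl)-5-(methoxymethoxy)phenyl diethylcarbamate
Conditions: TMSOCH2CH2OTMS, TMSOTf (cat.), CH2Cl2, -78 to -20 °C; pyridine quench
Reagents that add atoms: 1,2-bis(trimethylsilyloxy)ethane, C[Si](C)(C)OCCO[Si](C)(C)C
Why: Noyori acetalisation; the aprotic low-temperature conditions should form the dioxolane without the protic acid and heat that would exchange the aryl methoxymethyl acetal, and the carbamate is inert.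

Step 4
Reactants: 4 2-(1,3-dioxolan-2-yl)-5-(methoxymethoxy)phenyl diethylcarbamate
Product: 6 6-(1,3-dioxolan-2-yl)-3-(methoxymethoxy)-2-(trimethylsilyl)phenyl diethylcarbamate, via C3 aryllithium 5 (not isolated)
Conditions: s-BuLi, TMEDA, THF, -78 °C; then TMSCl, -78 °C to rt
Reagents that add atoms: chlorotrimethylsilane, C[Si](C)(C)Cl
Why: Directed ortho-metalation; C3-H lies between the carbamate and the methoxymethoxy group and is activated by both, so deprotonation should occur there and not at C5 or C6, and at -78 °C the aryllithium should be silylated before the carbamoyl group can migrate (anionic ortho-Fries shift).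

Step 5
Reactants: 6 6-(1,3-dioxolan-2-yl)-3-(methoxymethoxy)-2-(trimethylsilyl)phenyl diethylcarbamate
Product: 7 6-(1,3-dioxolan-2-yl)-3-(methoxymethoxy)-2-(trimethylsilyl)phenol
Conditions: Cp2Zr(H)Cl (excess), THF, rt; pH 7 buffer work-up
Reagents that add atoms: none
Why: Reductive cleavage of an aryl O-carbamate by hydrozirconation of the carbonyl group and collapse of the adduct to the aryloxide and a formamide; the reagent is neither a strong base nor an acid, so the aryl-silicon bond, the dioxolane and the methoxymethyl ether should be left alone.

Step 6
Reactants: 7 6-(1,3-dioxolan-2-yl)-3-(methoxymethoxy)-2-(trimethylsilyl)phenol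
Product: 8 6-(1,3-dioxolan-2-yl)-3-(methoxymethoxy)-2-(trimethylsilyl)phenyl trifluoromethanesulfonate
Conditions: Tf2O, pyridine, CH2Cl2, 0 °C; NaHCO3 work-up
Reagents that add atoms: trifluoromethanesulfonic anhydride, O=S(=O)(OS(=O)(=O)C(F)(F)F)C(F)(F)F
Why: O-sulfonylation of the phenol; the small and highly electrophilic N-triflylpyridinium ion should reach the hydroxyl between its two neighbours, and the buffered anhydrous medium spares both acetals.

Step 7
Reactants: 9 2-methylbut-3-en-2-ol
Product: 10 3-methoxy-3-methylbut-1-ene
Conditions: NaH, MeI, DMF, 0 °C to rt; product distilled from the mixture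
Reagents that add atoms: iodomethane, CI
Why: Williamson ether synthesis of a tertiary alkoxide with an unhindered methyl electrophile; the volatile ether is separated from the high-boiling solvent by distillation.

Step 8
Reactants: 8 6-(1,3-dioxolan-2-yl)-3-(methoxymethoxy)-2-(trimethylsilyl)phenyl trifluoromethanesulfonate, 10 3-methoxy-3-methylbut-1-ene
Product: 13 2-[2-methoxy-4-(methoxymethoxy)-3-(3-methylbut-2-en-1-yl)phenyl]-1,3-dioxolane, via aryne 11 (not isolated), via oxonium zwitterion 12 (not isolated)
Conditions: CsF, 18-crown-6, toluene/10 (large excess), rt to 50 °C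
Reagents that add atoms: none
Why: Proposed new method: fluoride attacks silicon on C3 and the C2 triflate leaves, which is the standard silyl triflate route to an aryne and here gives the C2-C3 aryne 11. The ether oxygen of 10 adds to C2 and gives the aryl(methyl)(tert-allyl)oxonium ion 12 with a carbanion on C3. The C3 lone pair then attacks the CH2 terminus of the vinyl group through a six-membered cyclic transition state while the weak tertiary C-O bond breaks, a charge-accelerated and formally [3,3] allyl shift that leaves OMe on C2 and turns the 1,1-dimethylallyl unit into a prenyl group on C3; collapse of a tight aryl anion and dimethylallyl cation pair at the less hindered terminus would give the same product. The closest known reaction type is the aryne aza-Claisen rearrangement of tertiary allylamines, together with the addition of ethers to arynes; a methyl tert-allyl ether has not been used in this way. No ring is closed and no stereocentre is formed. The step needs O-addition at C2 and not at C3: the σ-withdrawing C4 alkoxy group distorts the aryne so that a nucleophile adds to the distal carbon C2 and the negative charge develops on C3 next to oxygen, as with 3-alkoxyarynes in general. It also needs allyl transfer to outrun proton transfer to C3, which is why a solvent without acidic C-H bonds is used in place of acetonitrile, and the quaternary allylic carbon of 10 rules out an ene reaction with the aryne.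

Step 9
Reactants: 13 2-[2-methoxy-4-(methoxymethoxy)-3-(3-methylbut-2-en-1-yl)phenyl]-1,3-dioxolane
Product: 14 2-methoxy-4-(methoxymethoxy)-3-(3-methylbut-2-en-1-yl)benzaldehyde
Conditions: AcOH, THF/H2O, rt to 40 °C
Reagents that add atoms: water, O
Why: Acetal hydrolysis; the dioxolane of an electron-rich benzaldehyde ionises to an aryl-stabilised oxocarbenium ion far more easily than the aryl methoxymethyl ether does, so dilute acetic acid should free the aldehyde only, and it is too weak to protonate the prenyl alkene.

Step 10
Reactants: 15 3,4-dihydroxyacetophenone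
Product: 16 1-[3,4-bis(methoxymethoxy)phenyl]ethan-1-one
Conditions: MOMCl (2.5 equiv), K2CO3, acetone, reflux
Reagents that add atoms: chloromethyl methyl ether, COCCl
Why: Twofold Williamson-type O-alkylation; masking the catechol keeps it from air oxidation in base and from forming a dianion that would deactivate the ketone in the aldol step.

Step 11
Reactants: 14 2-methoxy-4-(methoxymethoxy)-3-(3-methylbut-2-en-1-yl)benzaldehyde, 16 1-[3,4-bis(methoxymethoxy)phenyl]ethan-1-one
Product: 18 (E)-1-[3,4-bis(methoxymethoxy)phenyl]-3-[2-methoxy-4-(methoxymethoxy)-3-(3-methylbut-2-en-1-yl)phenyl]prop-2-en-1-one, via aldol adduct 17 (not isolated)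
Conditions: KOH, EtOH/H2O, rt
Reagents that add atoms: none
Why: Claisen-Schmidt condensation; the methyl ketone enolate adds to the non-enolisable aldehyde and the β-hydroxy ketone loses water by an E1cB pathway to the conjugated enone, whose E isomer is strongly favoured thermodynamically; the acetal ethers, the methyl ether and the prenyl group are stable to hydroxide.

Step 12
Reactants: 18 (E)-1-[3,4-bis(methoxymethoxy)phenyl]-3-[2-methoxy-4-(methoxymethoxy)-3-(3-methylbut-2-en-1-yl)phenyl]prop-2-en-1-one
Product: 19 licoagrochalcone C, (E)-1-(3,4-dihydroxyphenyl)-3-[4-hydroxy-2-methoxy-3-(3-methylbut-2-en-1-yl)phenyl]prop-2-en-1-one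
Conditions: HCl (3 M aq), MeOH, rt to 40 °C
Reagents that add atoms: none
Why: Acid-catalysed acetal exchange of the three aryl methoxymethyl ethers with methanol; the acid is kept dilute and the exposure short so that the prenyl alkene beside the freed C4 hydroxyl is not protonated, the E enone is not isomerised, and ring A has no hydroxyl ortho to the carbonyl that could close a flavanone.

## Compound list

1 | 2,4-dihydroxybenzaldehyde | O=Cc1ccc(O)cc1O | starting material
2 | 2-hydroxy-4-(methoxymethoxy)benzaldehyde | COCOc1ccc(C=O)c(O)c1 | intermediate
3 | 2-formyl-5-(methoxymethoxy)phenyl diethylcarbamate | CCN(CC)C(=O)Oc1cc(OCOC)ccc1C=O | intermediate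
4 | 2-(1,3-dioxolan-2-yl)-5-(methoxymethoxy)phenyl diethylcarbamate | CCN(CC)C(=O)Oc1cc(OCOC)ccc1C1OCCO1 | intermediate
5 | {2-[(diethylcarbamoyl)oxy]-3-(1,3-dioxolan-2-yl)-6-(methoxymethoxy)phenyl}lithium (C3 aryllithium, not isolated) | [Li]c1c(OCOC)ccc(C2OCCO2)c1OC(=O)N(CC)CC | intermediate
6 | 6-(1,3-dioxolan-2-yl)-3-(methoxymethoxy)-2-(trimethylsilyl)phenyl diethylcarbamate | CCN(CC)C(=O)Oc1c(C2OCCO2)ccc(OCOC)c1[Si](C)(C)C | intermediate
7 | 6-(1,3-dioxolan-2-yl)-3-(methoxymethoxy)-2-(trimethylsilyl)phenol | COCOc1ccc(C2OCCO2)c(O)c1[Si](C)(C)C | intermediate
8 | 6-(1,3-dioxolan-2-yl)-3-(methoxymethoxy)-2-(trimethylsilyl)phenyl trifluoromethanesulfonate | COCOc1ccc(C2OCCO2)c(OS(=O)(=O)C(F)(F)F)c1[Si](C)(C)C | intermediate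
9 | 2-methylbut-3-en-2-ol | CC(C)(O)C=C | starting material
10 | 3-methoxy-3-methylbut-1-ene | COC(C)(C)C=C | intermediate
11 | 3-(1,3-dioxolan-2-yl)-6-(methoxymethoxy)-1,2-didehydrobenzene (C2-C3 aryne, not isolated) | COCOC1=CC=C(C2OCCO2)C#C1 | intermediate
12 | [6-(1,3-dioxolan-2-yl)-3-(methoxymethoxy)benzen-2-id-1-yl](methyl)(2-methylbut-3-en-2-yl)oxonium (zwitterion, not isolated) | COCOc1ccc(C2OCCO2)c([O+](C)C(C)(C)C=C)[c-]1 | intermediate
13 | 2-[2-methoxy-4-(methoxymethoxy)-3-(3-methylbut-2-en-1-yl)phenyl]-1,3-dioxolane | COCOc1ccc(C2OCCO2)c(OC)c1CC=C(C)C | intermediate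
14 | 2-methoxy-4-(methoxymethoxy)-3-(3-methylbut-2-en-1-yl)benzaldehyde | COCOc1ccc(C=O)c(OC)c1CC=C(C)C | intermediate
15 | 3,4-dihydroxyacetophenone | CC(=O)c1ccc(O)c(O)c1 | starting material
16 | 1-[3,4-bis(methoxymethoxy)phenyl]ethan-1-one | CC(=O)c1ccc(OCOC)c(OCOC)c1 | intermediate
17 | racemic 1-[3,4-bis(methoxymethoxy)phenyl]-3-hydroxy-3-[2-methoxy-4-(methoxymethoxy)-3-(3-methylbut-2-en-1-yl)phenyl]propan-1-one (aldol adduct, not isolated) | COCOc1ccc(C(=O)CC(O)c2ccc(OCOC)c(CC=C(C)C)c2OC)cc1OCOC | intermediate
18 | (E)-1-[3,4-bis(methoxymethoxy)phenyl]-3-[2-methoxy-4-(methoxymethoxy)-3-(3-methylbut-2-en-1-yl)phenyl]prop-2-en-1-one | COCOc1ccc(C(=O)/C=C/c2ccc(OCOC)c(CC=C(C)C)c2OC)cc1OCOC | intermediate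
19 | licoagrochalcone C, (E)-1-(3,4-dihydroxyphenyl)-3-[4-hydroxy-2-methoxy-3-(3-methylbut-2-en-1-yl)phenyl]prop-2-en-1-one | COc1c(/C=C/C(=O)c2ccc(O)c(O)c2)ccc(O)c1CC=C(C)C | target

## Step count and least certain steps

Total step count: 12. Longest linear sequence: 10 steps, from 1 to 19 through steps 1 to 6, 8, 9, 11 and 12. Steps 7 and 10 are side branches of one step each.

Step 8 (key step). Three things may go wrong. Capture of the aryne by the hindered, weakly nucleophilic ether may be too slow, so that the aryne is consumed by self-addition or by fluoride. After O-addition, proton transfer to the C3 carbanion may outrun allyl transfer; the proton can come from a geminal methyl group of the oxonium ion, with loss of isoprene, or from the medium. O-addition may also go partly to C3, because C2 is shielded by the neighbouring dioxolanyl group. The fallback uses known chemistry, sets out from 2 and returns to the route at 13. O-Methylation of 2 (MeI, K2CO3, DMF) should give 2-methoxy-4-(methoxymethoxy)benzaldehyde F1. Acetalisation as in step 3 should give 2-[2-methoxy-4-(methoxymethoxy)phenyl]-1,3-dioxolane F2. Directed lithiation between the two ether oxygens (n-BuLi, TMEDA, THF, 0 °C) should give the C3 aryllithium F3, which is alkylated with 1-bromo-3-methylbut-2-ene in the presence of catalytic CuBr·SMe2 to give 13. The aryne is abandoned and the end game stays as it is.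

Step 5. Hydrozirconation of a carbonyl group shielded by the silyl group on one side and the acetal-bearing carbon on the other may be slow. The freed ortho-hydroxyaryl acetal may lose its dioxolane during work-up or chromatography, and the electron-rich aryl silane may be protodesilylated. The fallback changes the directing group, sets out from 4 and returns at 8, replacing steps 4 to 6. The still unhindered carbamate of 4 is cleaved with Cp2Zr(H)Cl to 2-(1,3-dioxolan-2-yl)-5-(methoxymethoxy)phenol F4. Isopropyl isocyanate and Et3N convert it into 2-(1,3-dioxolan-2-yl)-5-(methoxymethoxy)phenyl propan-2-ylcarbamate F5. In one flask F5 is N-silylated (TBSOTf, TMEDA) to the N-silyl carbamate F6, lithiated at C3 (n-BuLi, TMEDA, -78 °C) to the aryllithium F7 and quenched with TMSCl to the N,C-disilyl compound F8. Aqueous NH4Cl work-up removes the N-silyl group and gives 6-(1,3-dioxolan-2-yl)-3-(methoxymethoxy)-2-(trimethylsilyl)phenyl propan-2-ylcarbamate F9. DBU and Et2NH in MeCN at 40 °C expel isopropyl isocyanate from F9 by an E1cB pathway, and the phenoxide of 7 is triflated in the same flask with PhNTf2 to give 8, so the free phenol never sees a work-up.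

Step 12. The acid that removes the acetal ethers may also protonate the prenyl alkene, and the freed C4 hydroxyl can then add to it with closure of a chroman ring; hydration of the alkene is a second loss. The fallback moves the only acid treatment to an earlier, simpler compound and ends under palladium catalysis. It sets out from 13 and 15 and returns at 19. Dilute HCl in THF/H2O removes the dioxolane and the methoxymethyl group of 13 together and should give 4-hydroxy-2-methoxy-3-(3-methylbut-2-en-1-yl)benzaldehyde F10; here the hydroxyl para to the formyl group is a poor nucleophile toward the prenyl group, and neither an enone nor a catechol is present. Allyl bromide and K2CO3 in DMF convert F10 into 2-methoxy-3-(3-methylbut-2-en-1-yl)-4-(prop-2-en-1-yloxy)benzaldehyde F11, and 15 into 1-[3,4-bis(prop-2-en-1-yloxy)phenyl]ethan-1-one F12. Claisen-Schmidt condensation of F11 and F12 (KOH, EtOH/H2O) passes through the aldol adduct F13 to the tris(allyl ether) chalcone F14. Pd(PPh3)4 (zerovalent palladium) with K2CO3 in MeOH transfers the three allyl groups to methoxide and gives 19 without any acid.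

## Further compounds

F1 | step 8 | 2-methoxy-4-(methoxymethoxy)benzaldehyde | COCOc1ccc(C=O)c(OC)c1
F2 | step 8 | 2-[2-methoxy-4-(methoxymethoxy)phenyl]-1,3-dioxolane | COCOc1ccc(C2OCCO2)c(OC)c1
F3 | step 8 | [3-(1,3-dioxolan-2-yl)-2-methoxy-6-(methoxymethoxy)phenyl]lithium | [Li]c1c(OC)c(C2OCCO2)ccc1OCOC
F4 | step 5 | 2-(1,3-dioxolan-2-yl)-5-(methoxymethoxy)phenol | COCOc1ccc(C2OCCO2)c(O)c1
F5 | step 5 | 2-(1,3-dioxolan-2-yl)-5-(methoxymethoxy)phenyl propan-2-ylcarbamate | COCOc1ccc(C2OCCO2)c(OC(=O)NC(C)C)c1
F6 | step 5 | 2-(1,3-dioxolan-2-yl)-5-(methoxymethoxy)phenyl [tert-butyl(dimethyl)silyl](propan-2-yl)carbamate | COCOc1ccc(C2OCCO2)c(OC(=O)N(C(C)C)[Si](C)(C)C(C)(C)C)c1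
F7 | step 5 | {2-({[tert-butyl(dimethyl)silyl](propan-2-yl)carbamoyl}oxy)-3-(1,3-dioxolan-2-yl)-6-(methoxymethoxy)phenyl}lithium | [Li]c1c(OCOC)ccc(C2OCCO2)c1OC(=O)N(C(C)C)[Si](C)(C)C(C)(C)C
F8 | step 5 | 6-(1,3-dioxolan-2-yl)-3-(methoxymethoxy)-2-(trimethylsilyl)phenyl [tert-butyl(dimethyl)silyl](propan-2-yl)carbamate | COCOc1ccc(C2OCCO2)c(OC(=O)N(C(C)C)[Si](C)(C)C(C)(C)C)c1[Si](C)(C)C
F9 | step 5 | 6-(1,3-dioxolan-2-yl)-3-(methoxymethoxy)-2-(trimethylsilyl)phenyl propan-2-ylcarbamate | COCOc1ccc(C2OCCO2)c(OC(=O)NC(C)C)c1[Si](C)(C)C
F10 | step 12 | 4-hydroxy-2-methoxy-3-(3-methylbut-2-en-1-yl)benzaldehyde | COc1c(C=O)ccc(O)c1CC=C(C)C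
F11 | step 12 | 2-methoxy-3-(3-methylbut-2-en-1-yl)-4-(prop-2-en-1-yloxy)benzaldehyde | C=CCOc1ccc(C=O)c(OC)c1CC=C(C)C
F12 | step 12 | 1-[3,4-bis(prop-2-en-1-yloxy)phenyl]ethan-1-one | CC(=O)c1ccc(OCC=C)c(OCC=C)c1
F13 | step 12 | racemic 1-[3,4-bis(prop-2-en-1-yloxy)phenyl]-3-hydroxy-3-[2-methoxy-3-(3-methylbut-2-en-1-yl)-4-(prop-2-en-1-yloxy)phenyl]propan-1-one | C=CCOc1ccc(C(=O)CC(O)c2ccc(OCC=C)c(CC=C(C)C)c2OC)cc1OCC=C
F14 | step 12 | (E)-1-[3,4-bis(prop-2-en-1-yloxy)phenyl]-3-[2-methoxy-3-(3-methylbut-2-en-1-yl)-4-(prop-2-en-1-yloxy)phenyl]prop-2-en-1-one | C=CCOc1ccc(C(=O)/C=C/c2ccc(OCC=C)c(CC=C(C)C)c2OC)cc1OCC=C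
A1 | alternative 1 | methyl 7,7-dimethoxy-4-(3-methylbut-2-en-1-yl)-3,5-dioxoheptanoate | COC(=O)CC(=O)C(CC=C(C)C)C(=O)CC(OC)OC
A2 | alternative 1 | methyl 2,4-dihydroxy-3-(3-methylbut-2-en-1-yl)benzoate | COC(=O)c1ccc(O)c(CC=C(C)C)c1O
A3 | alternative 2 | 2,3-bis(trimethylsilyloxy)buta-1,3-diene | C=C(O[Si](C)(C)C)C(=C)O[Si](C)(C)C
A4 | alternative 2 | (E)-1-[4-(tert-butyldimethylsilyloxy)-2-methoxy-3-(3-methylbut-2-en-1-yl)phenyl]pent-1-en-4-yn-3-one | C#CC(=O)/C=C/c1ccc(O[Si](C)(C)C(C)(C)C)c(CC=C(C)C)c1OC
A5 | alternative 2 | (E)-1-[4,5-bis(trimethylsilyloxy)cyclohexa-1,4-dien-1-yl]-3-[4-(tert-butyldimethylsilyloxy)-2-methoxy-3-(3-methylbut-2-en-1-yl)phenyl]prop-2-en-1-one | C[Si](C)(C)OC1=C(O[Si](C)(C)C)CC(C(=O)/C=C/c2ccc(O[Si](C)(C)C(C)(C)C)c(CC=C(C)C)c2OC)=CC1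
A6 | alternative 3 | 2-{[tri(propan-2-yl)silyl]oxymethyl}cyclobut-2-en-1-one | O=C1CC=C1CO[Si](C(C)C)(C(C)C)C(C)C
A7 | alternative 3 | 1-methoxy-5-methylhex-4-en-1-yne | COC#CCC=C(C)C
A8 | alternative 3 | 3-methoxy-2-(3-methylbut-2-en-1-yl)-4-{[tri(propan-2-yl)silyl]oxymethyl}phenol | COc1c(CO[Si](C(C)C)(C(C)C)C(C)C)ccc(O)c1CC=C(C)C
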